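Everything rests on cutting the enyne at its C(sp)–C(sp2) single bond, C5'–C6' of the hexadec-6-ene-4,15-diynyl chain (primed atoms; C1' sits on ring carbon C6). The key step exploits that the C6'–C16' segment, the E C6'=C7' alkene plus the terminal C15'≡C16' alkyne, is a mono-hydrometalated, C2-symmetric undeca-1,10-diyne: syn-hydrozirconation of one terminus and palladium-catalysed coupling of the alkenylzirconocene with a 1-bromoalkyne set the E geometry, form the bond and leave the far alkyne free, with no protecting group and no base near the 1,2-dioxane ring. The bromoalkyne already holds the (3S,6R)-peroxyketal, made by SN2 closure of a hydroperoxy ketal onto a chiral mesylate.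

Key step: step 10

Assumption: epoxide 5 and diyne 16 are treated as catalogue compounds (5 is the hydrolytic-kinetic-resolution product of the racemic epoxide; 16 is the double acetylide alkylation product of 1,7-dibromoheptane).

Step 1
Reactants: 1 (4-bromobut-1-yn-1-yl)trimethylsilane; 2 3-chloro-2-(chloromethyl)prop-1-ene
Product: 4 [6-(chloromethyl)hept-6-en-1-yn-1-yl]trimethylsilane, via homopropargyl Grignard reagent 3 (not isolated)
Conditions: Mg, THF, 40 °C; then added to 2 (3 equiv), CuI (5 mol %), THF, −20 °C to rt
Reagents that add atoms: none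
Why: Copper-catalysed allylic substitution of a Grignard reagent on the symmetrical bis-allylic chloride, in which SN2 and SN2' attack give the same product and the excess of 2 suppresses a second substitution, while the C-silyl group masks the acidic alkyne hydrogen.

Step 2
Reactants: 4 [6-(chloromethyl)hept-6-en-1-yn-1-yl]trimethylsilane; 5 (2S)-2-{2-[(tert-butyldimethylsilyl)oxy]ethyl}oxirane
Product: 7 (3R)-1-[(tert-butyldimethylsilyl)oxy]-6-methylidene-11-(trimethylsilyl)undec-10-yn-3-ol, via allylic Grignard reagent 6 (not isolated)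
Conditions: Mg (excess), THF, 0 °C, slow addition; then 5, CuI (10 mol %), THF, −30 to 0 °C
Reagents that add atoms: none
Why: Copper-assisted ring opening of a terminal epoxide by an allylic Grignard reagent at the unsubstituted carbon, so no bond to the stereocentre is broken and the configuration of 5 is carried into the carbinol (the descriptor becomes R only through a change of priorities).

Step 3
Reactants: 7 (3R)-1-[(tert-butyldimethylsilyl)oxy]-6-methylidene-11-(trimethylsilyl)undec-10-yn-3-ol
Product: 8 (3R)-1-[(tert-butyldimethylsilyl)oxy]-6-methylidene-11-(trimethylsilyl)undec-10-yn-3-yl methanesulfonate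
Conditions: MsCl, Et3N, CH2Cl2, 0 °C
Reagents that add atoms: methanesulfonyl chloride, CS(=O)(=O)Cl
Why: O-sulfonylation with retention turns the carbinol into the leaving group for the later SN2 closure, and the silyloxyethyl arm (a masked acetate) leaves no acidic hydrogen beside it, so E1cB loss of the sulfonate is excluded.

Step 4
Reactants: 8 (3R)-1-[(tert-butyldimethylsilyl)oxy]-6-methylidene-11-(trimethylsilyl)undec-10-yn-3-yl methanesulfonate
Product: 10 (3R)-1-[(tert-butyldimethylsilyl)oxy]-6-hydroperoxy-6-methoxy-11-(trimethylsilyl)undec-10-yn-3-yl methanesulfonate as both C6 epimers, via carbonyl oxide 9 (not isolated)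
Conditions: O3, CH2Cl2/MeOH (4:1), −78 °C; N2 purge
Reagents that add atoms: ozone, [O-][O+]=O; methanol, CO
Why: Criegee ozonolysis of the 1,1-disubstituted alkene, which reacts far faster than the silylalkyne; the primary ozonide should fragment to formaldehyde and the more substituted carbonyl oxide, which methanol traps as the α-methoxy hydroperoxide.

Step 5
Reactants: 10 (3R)-1-[(tert-butyldimethylsilyl)oxy]-6-hydroperoxy-6-methoxy-11-(trimethylsilyl)undec-10-yn-3-yl methanesulfonate
Product: 11 tert-butyl(2-{(3S)-6-methoxy-6-[5-(trimethylsilyl)pent-4-yn-1-yl]-1,2-dioxan-3-yl}ethoxy)dimethylsilane as both C6 epimers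
Conditions: KOtBu (1.1 equiv), 18-crown-6, THF, 0 °C
Reagents that add atoms: none
Why: Intramolecular peroxide alkylation (Williamson-type 6-exo-tet SN2 of the hydroperoxide anion on the secondary mesylate) closes the 1,2-dioxane with inversion and so sets C3 as S; the ketal carbon C6 stays an epimer mixture until step 8.

Step 6
Reactants: 11 tert-butyl(2-{(3S)-6-methoxy-6-[5-(trimethylsilyl)pent-4-yn-1-yl]-1,2-dioxan-3-yl}ethoxy)dimethylsilane
Product: 12 2-[(3S)-6-methoxy-6-(pent-4-yn-1-yl)-1,2-dioxan-3-yl]ethan-1-ol as both C6 epimers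
Conditions: TBAF, AcOH, THF, 0 °C to rt
Reagents that add atoms: none
Why: Fluoride-mediated desilylation removes the O-silyl ether and the C-silyl group in one operation, and the acetic acid buffer guards the secondary peroxide C–H against Kornblum–DeLaMare fragmentation.

Step 7
Reactants: 12 2-[(3S)-6-methoxy-6-(pent-4-yn-1-yl)-1,2-dioxan-3-yl]ethan-1-ol
Product: 13 2-[(3S)-6-methoxy-6-(pent-4-yn-1-yl)-1,2-dioxan-3-yl]acetic acid as both C6 epimers
Conditions: TEMPO (cat.), PhI(OAc)2 (2.2 equiv), MeCN/H2O (1:1), rt
Reagents that add atoms: water, O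
Why: Oxoammonium-catalysed oxidation of the primary alcohol through the aldehyde hydrate to the acid under near-neutral conditions that spare the peroxide and the terminal alkyne; any partial hydrolysis of the methyl ketal is repaired in step 8.

Step 8
Reactants: 13 2-[(3S)-6-methoxy-6-(pent-4-yn-1-yl)-1,2-dioxan-3-yl]acetic acid
Product: 14 methyl 2-[(3S,6R)-6-methoxy-6-(pent-4-yn-1-yl)-1,2-dioxan-3-yl]acetate
Conditions: MeOH, TsOH·H2O (cat.), rt
Reagents that add atoms: methanol, CO
Why: Fischer esterification under conditions that also ionise the peroxyketal reversibly to a cyclic peroxycarbenium ion, so C6 should equilibrate by methanol exchange towards the epimer with axial methoxy (anomeric stabilisation) and both carbon substituents equatorial, which is 6R with methoxy cis to the acetate arm; the minor C6 epimer is separated by chromatography and resubmitted.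

Step 9
Reactants: 14 methyl 2-[(3S,6R)-6-methoxy-6-(pent-4-yn-1-yl)-1,2-dioxan-3-yl]acetate
Product: 15 methyl 2-[(3S,6R)-6-(5-bromopent-4-yn-1-yl)-6-methoxy-1,2-dioxan-3-yl]acetate
Conditions: NBS, AgNO3 (10 mol %), acetone, rt, dark
Reagents that add atoms: N-bromosuccinimide, O=C1CCC(=O)N1Br
Why: Silver-catalysed electrophilic bromination of the terminal alkyne via the silver acetylide gives the 1-bromoalkyne under neutral conditions that leave both stereocentres, the ester and the O–O bond untouched.

Step 10
Reactants: 15 methyl 2-[(3S,6R)-6-(5-bromopent-4-yn-1-yl)-6-methoxy-1,2-dioxan-3-yl]acetate; 16 undeca-1,10-diyne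
Product: 18 methyl 2-[(3S,6R)-6-[(6E)-hexadec-6-ene-4,15-diyn-1-yl]-6-methoxy-1,2-dioxan-3-yl]acetate, via alkenylzirconocene chloride 17 (not isolated)
Conditions: 16 (4.5 equiv), Cp2Zr(H)Cl (1.5 equiv), THF, rt; then 15 (1.0 equiv), Pd(PPh3)4 (5 mol %), THF, 0 °C to rt, dark
Reagents that add atoms: none
Why: Cp2Zr(H)Cl adds syn and anti-Markovnikov across one terminal triple bond of the C2-symmetric diyne 16 (used in excess so that statistics favour single hydrozirconation) to give the E-alkenylzirconocene 17 with zirconium on the terminal carbon; zerovalent palladium then inserts into the C(sp)–Br bond of 15, the alkenyl group passes from zirconium to palladium with retention, and reductive elimination forms the C5'–C6' bond. The closest known reaction type is the Negishi-type hydrozirconation/palladium-catalysed cross-coupling of alkenylzirconocene chlorides with 1-haloalkynes to give E-enynes. No ring is closed and no stereocentre is created; the only stereochemical element formed, the E C6'=C7' double bond, is fixed by the syn hydrometalation and the stereoretentive transmetalation and reductive elimination. The step needs chemoselectivity for the C(sp)–Br bond over the O–O bond, the ester and the free C≡C–H groups: without base, amine or copper the remaining terminal alkyne of 17 and the excess 16 are not metalated, the β-peroxy ester cannot undergo E1cB ring opening, and the weakly nucleophilic C–Zr bond together with fast oxidative addition into the bromoalkyne should leave the dialkyl peroxyketal untouched. Both stereocentres of 15 (3S,6R) are carried through unchanged.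

Compound list
1 | (4-bromobut-1-yn-1-yl)trimethylsilane | C[Si](C)(C)C#CCCBr | starting material
2 | 3-chloro-2-(chloromethyl)prop-1-ene | ClCC(=C)CCl | starting material
3 | [4-(trimethylsilyl)but-3-yn-1-yl]magnesium bromide | C[Si](C)(C)C#CCC[Mg]Br | intermediate
4 | [6-(chloromethyl)hept-6-en-1-yn-1-yl]trimethylsilane | C[Si](C)(C)C#CCCCC(=C)CCl | intermediate
5 | (2S)-2-{2-[(tert-butyldimethylsilyl)oxy]ethyl}oxirane | C1[C@H](CCO[Si](C)(C)C(C)(C)C)O1 | starting material
6 | [2-methylidene-7-(trimethylsilyl)hept-6-yn-1-yl]magnesium chloride | C[Si](C)(C)C#CCCCC(=C)C[Mg]Cl | intermediate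
7 | (3R)-1-[(tert-butyldimethylsilyl)oxy]-6-methylidene-11-(trimethylsilyl)undec-10-yn-3-ol | C[Si](C)(C)C#CCCCC(=C)CC[C@H](CCO[Si](C)(C)C(C)(C)C)O | intermediate
8 | (3R)-1-[(tert-butyldimethylsilyl)oxy]-6-methylidene-11-(trimethylsilyl)undec-10-yn-3-yl methanesulfonate | C[Si](C)(C)C#CCCCC(=C)CC[C@H](CCO[Si](C)(C)C(C)(C)C)OS(C)(=O)=O | intermediate
9 | carbonyl oxide (ketone O-oxide) at C6 of the mesylate, formed with loss of formaldehyde | C[Si](C)(C)C#CCCCC(=[O+][O-])CC[C@H](CCO[Si](C)(C)C(C)(C)C)OS(C)(=O)=O | intermediate
10 | (3R)-1-[(tert-butyldimethylsilyl)oxy]-6-hydroperoxy-6-methoxy-11-(trimethylsilyl)undec-10-yn-3-yl methanesulfonate (both C6 epimers) | C[Si](C)(C)C#CCCCC(OC)(OO)CC[C@H](CCO[Si](C)(C)C(C)(C)C)OS(C)(=O)=O | intermediate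
11 | tert-butyl(2-{(3S)-6-methoxy-6-[5-(trimethylsilyl)pent-4-yn-1-yl]-1,2-dioxan-3-yl}ethoxy)dimethylsilane (both C6 epimers) | C[Si](C)(C)C#CCCCC1(OC)CC[C@@H](CCO[Si](C)(C)C(C)(C)C)OO1 | intermediate
12 | 2-[(3S)-6-methoxy-6-(pent-4-yn-1-yl)-1,2-dioxan-3-yl]ethan-1-ol (both C6 epimers) | C#CCCCC1(OC)CC[C@@H](CCO)OO1 | intermediate
13 | 2-[(3S)-6-methoxy-6-(pent-4-yn-1-yl)-1,2-dioxan-3-yl]acetic acid (both C6 epimers) | C#CCCCC1(OC)CC[C@@H](CC(=O)O)OO1 | intermediate
14 | methyl 2-[(3S,6R)-6-methoxy-6-(pent-4-yn-1-yl)-1,2-dioxan-3-yl]acetate | C#CCCC[C@]1(OC)CC[C@@H](CC(=O)OC)OO1 | intermediate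
15 | methyl 2-[(3S,6R)-6-(5-bromopent-4-yn-1-yl)-6-methoxy-1,2-dioxan-3-yl]acetate | BrC#CCCC[C@]1(OC)CC[C@@H](CC(=O)OC)OO1 | intermediate
16 | undeca-1,10-diyne | C#CCCCCCCCC#C | starting material
17 | chlorobis(cyclopentadienyl)[(1E)-undec-1-en-10-yn-1-yl]zirconium | C#CCCCCCCC/C=C/[Zr](Cl)(C1C=CC=C1)C1C=CC=C1 | intermediate
18 | methyl 2-[(3S,6R)-6-[(6E)-hexadec-6-ene-4,15-diyn-1-yl]-6-methoxy-1,2-dioxan-3-yl]acetate | C#CCCCCCCC/C=C/C#CCCC[C@]1(OC)CC[C@@H](CC(=O)OC)OO1 | target

Total step count: 10. Longest linear sequence: 10 steps (1 to 18); 5 and 16 enter as purchased fragments.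

Steps most likely to fail

Step 10. What may go wrong: double hydrozirconation of the diyne, slow transfer of the alkenyl group from zirconium to palladium (allowing halogen–metal exchange and homocoupling), or reductive cleavage of the O–O bond by the low-valent metals. The fallback reverses the polarity of the coupling; it sets out from 14 (with 16 as the source of the other half) and comes back at 18. Diyne 16 would be monosilylated (n-BuLi, 1 equiv, THF, −78 °C; Me3SiCl) to trimethyl(undeca-1,10-diyn-1-yl)silane F1. Its free terminus would then be hydrozirconated and iodinated (Cp2Zr(H)Cl, THF; I2) to [(10E)-11-iodoundec-10-en-1-yn-1-yl]trimethylsilane F2. Sonogashira coupling of F2 with the terminal alkyne 14 (PdCl2(PPh3)2, CuI, Et3N, THF, rt) should give methyl 2-[(3S,6R)-6-methoxy-6-[(6E)-16-(trimethylsilyl)hexadec-6-ene-4,15-diyn-1-yl]-1,2-dioxan-3-yl]acetate F3, and buffered fluoride (TBAF, AcOH, THF) would remove the C-silyl group to give 18.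

Step 5. What may go wrong: elimination of the secondary mesylate, or base-induced fragmentation of the hydroperoxy ketal, in place of ring closure. The fallback forms the C3–O bond first and the ketal last; it sets out from 8 and comes back at 12, bypassing 10 and 11. Ozonolysis of 8 with reductive work-up (O3, CH2Cl2, −78 °C; Me2S) would give (3R)-1-[(tert-butyldimethylsilyl)oxy]-6-oxo-11-(trimethylsilyl)undec-10-yn-3-yl methanesulfonate F4. Alkaline hydrogen peroxide (50% H2O2, KOH, MeOH/THF, 0 °C) should displace the mesylate with inversion, close the new hydroperoxide onto the ketone and cleave the alkynyl silane, giving (6S)-6-{2-[(tert-butyldimethylsilyl)oxy]ethyl}-3-(pent-4-yn-1-yl)-1,2-dioxan-3-ol F5 in one operation. Acidic methanol (TsOH cat., MeOH, rt) would then convert the peroxyhemiketal into the methyl ketal under thermodynamic control and remove the primary silyl ether, giving 12.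

Step 8. What may go wrong: acid-induced heterolysis of the peroxyketal leading to ring opening or Hock-type cleavage, or an unfavourable position of the C6 equilibrium in methanol. The fallback separates esterification from control of C6 and sets the ketal kinetically; it sets out from 13 and comes back at 14. Neutral methylation (Me3SiCHN2, toluene/MeOH, 0 °C) would give 14 together with its C6 epimer, methyl 2-[(3S,6S)-6-methoxy-6-(pent-4-yn-1-yl)-1,2-dioxan-3-yl]acetate F6, separable by chromatography. F6 would then be ionised under aprotic conditions (Me3SiOTf cat., Me3SiOMe, CH2Cl2, −78 °C) to the cyclic peroxycarbenium ion, whose stereoelectronically preferred axial capture by the silyl ether should return 14.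

Further compounds
F1 | step 10 | trimethyl(undeca-1,10-diyn-1-yl)silane | C[Si](C)(C)C#CCCCCCCCC#C
F2 | step 10 | [(10E)-11-iodoundec-10-en-1-yn-1-yl]trimethylsilane | C[Si](C)(C)C#CCCCCCCC/C=C/I
F3 | step 10 | methyl 2-[(3S,6R)-6-methoxy-6-[(6E)-16-(trimethylsilyl)hexadec-6-ene-4,15-diyn-1-yl]-1,2-dioxan-3-yl]acetate | C[Si](C)(C)C#CCCCCCCC/C=C/C#CCCC[C@]1(OC)CC[C@@H](CC(=O)OC)OO1
F4 | step 5 | (3R)-1-[(tert-butyldimethylsilyl)oxy]-6-oxo-11-(trimethylsilyl)undec-10-yn-3-yl methanesulfonate | C[Si](C)(C)C#CCCCC(=O)CC[C@H](CCO[Si](C)(C)C(C)(C)C)OS(C)(=O)=O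
F5 | step 5 | (6S)-6-{2-[(tert-butyldimethylsilyl)oxy]ethyl}-3-(pent-4-yn-1-yl)-1,2-dioxan-3-ol (both C3 epimers) | C#CCCCC1(O)CC[C@@H](CCO[Si](C)(C)C(C)(C)C)OO1
F6 | step 8 | methyl 2-[(3S,6S)-6-methoxy-6-(pent-4-yn-1-yl)-1,2-dioxan-3-yl]acetate | C#CCCC[C@@]1(OC)CC[C@@H](CC(=O)OC)OO1
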